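**Plan**
- Retrosynthesis: the pyranone ring is cut at C4–C4a and C3–C4 (CO taken out), which leaves the Z enol triflate of an aryl aryloxymethyl ketone. Ring B is then cut at C2'–C3' and C1'–C6' into an ynone and a 3-alkoxyfuran, and the ynone at its carbonyl–alkyne bond (C3–C1') and at O1–C2.
- Enabling feature: ring B carries four contiguous substituents, C1' (bond to C3), C2' (prenyl), C3' (OH) and C4' (OH). The alkyne carbons become C1' and C2', furan C2–C5 become C3'–C6', the furan ring oxygen ends as the C3' hydroxyl and the furan 3-alkoxy oxygen as the C4' oxygen.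
- Forward: ring A is phloroglucinol; O-alkylation and acetylide acylation give the ynone; ring B arises by Diels–Alder addition and aromatising bridge opening; the pyranone ring closes last by carbonylation onto ring A; fluoride, then acid, deprotect.
- Stereochemistry: the target has no stereocentre. The bridgehead centres of the cycloadduct are transient, and the one geometry that matters, the Z enol triflate, comes from the chelated potassium enolate.

Key step: step 6

Remark: unprimed locants refer to the chromone, primed ones to ring B; compounds 3, 6, 10 and 11 are taken as purchasable.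

**Step 1**
Reactants: 1 phloroglucinol (benzene-1,3,5-triol)
Product: 2 3,5-bis(methoxymethoxy)phenol
Conditions: MOMCl (2.1 equiv), i-Pr2NEt, DMF, 0 °C → rt
Reagents that add atoms: chloromethyl methyl ether (MOMCl), COCCl
Why: Statistical O-alkylation (acetal formation) of the C3-symmetric triphenol should give the bis-ether as the main fraction, separable from the mono- and tris-ethers, which can be recycled.

**Step 2**
Reactants: 2 3,5-bis(methoxymethoxy)phenol; 3 2-chloro-N-methoxy-N-methylacetamide
Product: 4 2-[3,5-bis(methoxymethoxy)phenoxy]-N-methoxy-N-methylacetamide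
Conditions: K2CO3, NaI (cat.), DMF, 60 °C
Reagents that add atoms: none
Why: Williamson ether synthesis of the phenoxide with an activated alpha-chloro amide (Finkelstein-assisted) should install the two-carbon unit directly at the acylating oxidation level.

**Step 3**
Reactants: 5 1-bromo-3-methylbut-2-ene (prenyl bromide); 6 ethynylmagnesium bromide
Product: 7 5-methylhex-4-en-1-yne
Conditions: CuCl (5 mol%), THF, 0 → 40 °C; distillation
Reagents that add atoms: none
Why: Copper-catalysed allylic substitution of a primary allylic bromide by an alkynyl Grignard reagent should take place at the unhindered CH2 terminus (SN2) and give the linear 1,4-enyne.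

**Step 4**
Reactants: 7 5-methylhex-4-en-1-yne; 4 2-[3,5-bis(methoxymethoxy)phenoxy]-N-methoxy-N-methylacetamide
Product: 9 1-[3,5-bis(methoxymethoxy)phenoxy]-7-methyloct-6-en-3-yn-2-one, via lithium acetylide 8 (not isolated)
Conditions: n-BuLi, THF, −78 °C; then 4, −78 → −30 °C; AcOH quench at −78 °C
Reagents that add atoms: none
Why: Weinreb ketone synthesis: the chelated tetrahedral adduct should persist until the acidic quench, so the ynone is released only under non-basic conditions that leave the skipped enyne unisomerised.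

**Step 5**
Reactants: 10 3-bromofuran; 11 2-(trimethylsilyl)ethanol
Product: 12 3-[2-(trimethylsilyl)ethoxy]furan
Conditions: CuI (10 mol%), 3,4,7,8-tetramethyl-1,10-phenanthroline (20 mol%), Cs2CO3, toluene, 110 °C (sealed tube)
Reagents that add atoms: none
Why: Ullmann-type copper-catalysed C–O coupling of a heteroaryl bromide with a primary alcohol should give the alkoxyfuran, the silylethyl group being chosen because fluoride can remove it later without touching the prenyl group.

**Step 6**
Reactants: 9 1-[3,5-bis(methoxymethoxy)phenoxy]-7-methyloct-6-en-3-yn-2-one; 12 3-[2-(trimethylsilyl)ethoxy]furan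
Product: 14 2-[3,5-bis(methoxymethoxy)phenoxy]-1-{3-hydroxy-2-(3-methylbut-2-en-1-yl)-4-[2-(trimethylsilyl)ethoxy]phenyl}ethan-1-one, via 7-oxanorbornadiene cycloadduct 13 (not isolated)
Conditions: 12 (1.5 equiv), PhMe (1 M), 60 °C; then pyridinium p-toluenesulfonate (cat.), rt
Reagents that add atoms: none
Why: The electron-rich furan and the electron-poor ynone should combine in a concerted but asynchronous Diels–Alder (4+2) cycloaddition, the closest known reaction type being the addition of 3-alkoxyfurans to acetylenic ketones with opening of the 7-oxanorbornadiene to a 2-alkoxyphenol. Ring B closes intermolecularly by two sigma bonds across the diene termini: furan C2, the most nucleophilic position beside the alkoxy-bearing carbon, joins the prenyl-bearing beta-carbon of the ynone (C3'–C2'), and furan C5 joins the acyl-bearing carbon (C6'–C1'). In 13 the bridge C–O bond at the former furan C5 should ionise, since the allyl cation so formed is conjugated to the enol ether oxygen at the former furan C3, and deprotonation at the remaining bridgehead then aromatises the ring with the bridge oxygen kept as the C3' hydroxyl. The two bridgehead stereocentres of 13 form as a racemate and disappear on aromatisation, so 14 has no stereocentre to control. The step needs one orientation of the cycloaddition and one direction of bridge opening, and both are dictated by the donor alkoxy group at furan C3 set against the acceptor carbonyl of the ynone. Neutral conditions and moderate temperature should leave the 1,4-enyne unisomerised.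

**Step 7**
Reactants: 14 2-[3,5-bis(methoxymethoxy)phenoxy]-1-{3-hydroxy-2-(3-methylbut-2-en-1-yl)-4-[2-(trimethylsilyl)ethoxy]phenyl}ethan-1-one
Product: 15 2-[3,5-bis(methoxymethoxy)phenoxy]-1-{3-(methoxymethoxy)-2-(3-methylbut-2-en-1-yl)-4-[2-(trimethylsilyl)ethoxy]phenyl}ethan-1-one
Conditions: MOMCl, i-Pr2NEt, CH2Cl2, 0 °C → rt
Reagents that add atoms: chloromethyl methyl ether (MOMCl), COCCl
Why: O-alkylation of the phenol to its methoxymethyl acetal under amine base should mask the only acidic OH before enolate chemistry without enolising the ketone.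

**Step 8**
Reactants: 15 2-[3,5-bis(methoxymethoxy)phenoxy]-1-{3-(methoxymethoxy)-2-(3-methylbut-2-en-1-yl)-4-[2-(trimethylsilyl)ethoxy]phenyl}ethan-1-one
Product: 17 (1Z)-2-[3,5-bis(methoxymethoxy)phenoxy]-1-{3-(methoxymethoxy)-2-(3-methylbut-2-en-1-yl)-4-[2-(trimethylsilyl)ethoxy]phenyl}ethen-1-yl trifluoromethanesulfonate, via potassium enolate 16 (not isolated)
Conditions: KN(SiMe3)2, THF, −78 °C; then PhNTf2, −78 → 0 °C
Reagents that add atoms: N-phenylbis(trifluoromethanesulfonimide) (PhNTf2), O=S(=O)(N(c1ccccc1)S(=O)(=O)C(F)(F)F)C(F)(F)F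
Why: Enolate O-sulfonylation: the OCH2 group is the only enolisable position, and the potassium enolate should be Z (aryloxy group chelated cis to the enolate oxygen and trans to the ortho-substituted aryl group), which puts the triflate cis to the ring A ether oxygen as the ring closure requires.

**Step 9**
Reactants: 17 (1Z)-2-[3,5-bis(methoxymethoxy)phenoxy]-1-{3-(methoxymethoxy)-2-(3-methylbut-2-en-1-yl)-4-[2-(trimethylsilyl)ethoxy]phenyl}ethen-1-yl trifluoromethanesulfonate
Product: 18 5,7-bis(methoxymethoxy)-3-{3-(methoxymethoxy)-2-(3-methylbut-2-en-1-yl)-4-[2-(trimethylsilyl)ethoxy]phenyl}-4H-chromen-4-one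
Conditions: Pd(OAc)2 (10 mol%), 1,3-bis(diphenylphosphino)propane (12 mol%), CsO2CCMe3 (2 equiv), CO (10 bar), DMF, 80 °C
Reagents that add atoms: carbon monoxide, [C-]#[O+]
Why: Proposed new method: oxidative addition of the enol triflate to zerovalent palladium should give a cationic alkenylpalladium species that inserts CO to an acylpalladium held by the Z geometry beside the ring A carbon ortho to the ether oxygen; pivalate-assisted palladation of this very electron-rich C–H position (or direct Friedel–Crafts-type attack of the arene on the acyl group) followed by C–C reductive elimination would close the pyranone ring, and either ortho position of the symmetric ring A gives the same product; the closest known reaction types are the palladium-catalysed cyclocarbonylation of 2-halobiaryls to fluorenones and the carbonylative C–H cyclisation of diaryl ethers to xanthones; the CO pressure is meant to make insertion outrun direct C–H alkenylation to a benzofuran.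

**Step 10**
Reactants: 18 5,7-bis(methoxymethoxy)-3-{3-(methoxymethoxy)-2-(3-methylbut-2-en-1-yl)-4-[2-(trimethylsilyl)ethoxy]phenyl}-4H-chromen-4-one
Product: 19 3-[4-hydroxy-3-(methoxymethoxy)-2-(3-methylbut-2-en-1-yl)phenyl]-5,7-bis(methoxymethoxy)-4H-chromen-4-one
Conditions: CsF, DMF, 90 °C; AcOH work-up
Reagents that add atoms: none
Why: Fluoride-induced beta-elimination (attack at silicon, loss of ethene) should cleave the aryl 2-(trimethylsilyl)ethyl ether, while the MOM acetals, the prenyl group and the chromone are inert to anhydrous fluoride.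

**Step 11**
Reactants: 19 3-[4-hydroxy-3-(methoxymethoxy)-2-(3-methylbut-2-en-1-yl)phenyl]-5,7-bis(methoxymethoxy)-4H-chromen-4-one
Product: 20 5,7,3',4'-tetrahydroxy-2'-(3,3-dimethylallyl)isoflavone, that is 3-[3,4-dihydroxy-2-(3-methylbut-2-en-1-yl)phenyl]-5,7-dihydroxy-4H-chromen-4-one
Conditions: HCl (1 M), MeOH/THF, 40 °C
Reagents that add atoms: none
Why: Acid-catalysed acetal exchange with methanol should remove the three MOM groups, dilute acid and moderate temperature being chosen so that cyclisation of the freed C3' hydroxyl onto the prenyl olefin does not compete and the catechol is released under non-oxidising conditions.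

**Compound list**
1 | phloroglucinol (benzene-1,3,5-triol) | Oc1cc(O)cc(O)c1 | starting material
2 | 3,5-bis(methoxymethoxy)phenol | COCOc1cc(O)cc(OCOC)c1 | intermediate
3 | 2-chloro-N-methoxy-N-methylacetamide | CON(C)C(=O)CCl | starting material
4 | 2-[3,5-bis(methoxymethoxy)phenoxy]-N-methoxy-N-methylacetamide | COCOc1cc(OCOC)cc(OCC(=O)N(C)OC)c1 | intermediate
5 | 1-bromo-3-methylbut-2-ene (prenyl bromide) | CC(C)=CCBr | starting material
6 | ethynylmagnesium bromide | C#C[Mg]Br | starting material
7 | 5-methylhex-4-en-1-yne | C#CCC=C(C)C | intermediate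
8 | lithium 5-methylhex-4-en-1-yn-1-ide | [Li]C#CCC=C(C)C | intermediate (not isolated)
9 | 1-[3,5-bis(methoxymethoxy)phenoxy]-7-methyloct-6-en-3-yn-2-one | COCOc1cc(OCOC)cc(OCC(=O)C#CCC=C(C)C)c1 | intermediate
10 | 3-bromofuran | Brc1ccoc1 | starting material
11 | 2-(trimethylsilyl)ethanol | C[Si](C)(C)CCO | starting material
12 | 3-[2-(trimethylsilyl)ethoxy]furan | C[Si](C)(C)CCOc1ccoc1 | intermediate
13 | 2-[3,5-bis(methoxymethoxy)phenoxy]-1-{3-(3-methylbut-2-en-1-yl)-5-[2-(trimethylsilyl)ethoxy]-7-oxabicyclo[2.2.1]hepta-2,5-dien-2-yl}ethan-1-one (racemic, one enantiomer drawn) | C[Si](C)(C)CCOC1=C[C@@H]2O[C@H]1C(CC=C(C)C)=C2C(=O)COc1cc(OCOC)cc(OCOC)c1 | intermediate (not isolated)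
14 | 2-[3,5-bis(methoxymethoxy)phenoxy]-1-{3-hydroxy-2-(3-methylbut-2-en-1-yl)-4-[2-(trimethylsilyl)ethoxy]phenyl}ethan-1-one | COCOc1cc(OCOC)cc(OCC(=O)c2ccc(OCC[Si](C)(C)C)c(O)c2CC=C(C)C)c1 | intermediate
15 | 2-[3,5-bis(methoxymethoxy)phenoxy]-1-{3-(methoxymethoxy)-2-(3-methylbut-2-en-1-yl)-4-[2-(trimethylsilyl)ethoxy]phenyl}ethan-1-one | COCOc1cc(OCOC)cc(OCC(=O)c2ccc(OCC[Si](C)(C)C)c(OCOC)c2CC=C(C)C)c1 | intermediate
16 | potassium (1Z)-2-[3,5-bis(methoxymethoxy)phenoxy]-1-{3-(methoxymethoxy)-2-(3-methylbut-2-en-1-yl)-4-[2-(trimethylsilyl)ethoxy]phenyl}ethen-1-olate | COCOc1cc(OCOC)cc(O/C=C(\[O-])c2ccc(OCC[Si](C)(C)C)c(OCOC)c2CC=C(C)C)c1.[K+] | intermediate (not isolated)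
17 | (1Z)-2-[3,5-bis(methoxymethoxy)phenoxy]-1-{3-(methoxymethoxy)-2-(3-methylbut-2-en-1-yl)-4-[2-(trimethylsilyl)ethoxy]phenyl}ethen-1-yl trifluoromethanesulfonate | COCOc1cc(OCOC)cc(O/C=C(\OS(=O)(=O)C(F)(F)F)c2ccc(OCC[Si](C)(C)C)c(OCOC)c2CC=C(C)C)c1 | intermediate
18 | 5,7-bis(methoxymethoxy)-3-{3-(methoxymethoxy)-2-(3-methylbut-2-en-1-yl)-4-[2-(trimethylsilyl)ethoxy]phenyl}-4H-chromen-4-one | COCOc1cc(OCOC)c2c(=O)c(-c3ccc(OCC[Si](C)(C)C)c(OCOC)c3CC=C(C)C)coc2c1 | intermediate
19 | 3-[4-hydroxy-3-(methoxymethoxy)-2-(3-methylbut-2-en-1-yl)phenyl]-5,7-bis(methoxymethoxy)-4H-chromen-4-one | COCOc1cc(OCOC)c2c(=O)c(-c3ccc(O)c(OCOC)c3CC=C(C)C)coc2c1 | intermediate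
20 | 5,7,3',4'-tetrahydroxy-2'-(3,3-dimethylallyl)isoflavone | CC(C)=CCc1c(-c2coc3cc(O)cc(O)c3c2=O)ccc(O)c1O | target

**Step count**
Total: 11 steps. Longest linear sequence: 9 steps (1, 2, 4, 6, 7, 8, 9, 10, 11); steps 3 and 5 are side branches.

**Steps most likely to fail**

1. Step 9. The alkenylpalladium may close directly onto ring A without taking up CO, may be captured by the prenyl olefin in a Heck-type cyclisation, or the acylpalladium may be intercepted by pivalate and never engage the arene. The fallback uses known chemistry and sets out from enol triflate 17. Hydroxycarbonylation (Pd(OAc)2, PPh3, potassium acetate, CO 1 atm, DMF, rt) should give, through the mixed acetic anhydride F1 that is hydrolysed on aqueous work-up, the Z acrylic acid F2. Brief treatment with trifluoroacetic anhydride in CH2Cl2 at 0 °C, quenched with bicarbonate to spare the acetals and the prenyl group, should then close the pyranone ring by intramolecular Friedel–Crafts acylation of the phloroglucinol-type ring through the mixed trifluoroacetic anhydride F3. The route is rejoined at 18.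

2. Step 6. Cycloaddition to the beta-alkyl ynone may be sluggish, conjugate addition of the furan may stop short of ring closure, or the 1,4-enyne may isomerise on prolonged heating. The fallback sets out from amide 4 together with furan 12 and delivers the prenyl group after ring B exists. Ethynylmagnesium bromide 6 (THF, 0 °C) should convert 4 into the terminal ynone F4, a far more reactive dienophile of the same polarisation. Its addition to 12 at room temperature should pass through the bridged cycloadduct F5 to the C2'-unsubstituted phenol F6. Tsuji–Trost O-alkylation (Pd(PPh3)4, methyl 2-methylbut-3-en-2-yl carbonate, THF) should give the 1,1-dimethylallyl ether F7. Its aromatic Claisen rearrangement (toluene, 110 °C) can end only at C2', the one free ortho position, and rejoins the route at 14.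

3. Step 5. The beta-silyl alkoxide may fragment with loss of ethene under hot basic conditions, and oxidative addition of the electron-rich, volatile bromofuran to copper may be slow. The fallback builds the furan ring instead of substituting it and sets out from alcohol 11. 3,3-Diethoxyprop-1-yne is lithiated (n-BuLi) and hydroxymethylated with paraformaldehyde to 4,4-diethoxybut-2-yn-1-ol F8. Stirred in 11 with Ph3PAuNTf2 (2 mol%) at room temperature, this acetal should undergo alkoxy exchange and gold-catalysed cycloisomerisation with loss of two molecules of ethanol, which rejoins the route at 12.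

**Further compounds**
F1 | step 9 | acetic (2Z)-3-[3,5-bis(methoxymethoxy)phenoxy]-2-{3-(methoxymethoxy)-2-(3-methylbut-2-en-1-yl)-4-[2-(trimethylsilyl)ethoxy]phenyl}prop-2-enoic anhydride | COCOc1cc(OCOC)cc(O/C=C(\C(=O)OC(C)=O)c2ccc(OCC[Si](C)(C)C)c(OCOC)c2CC=C(C)C)c1
F2 | step 9 | (2Z)-3-[3,5-bis(methoxymethoxy)phenoxy]-2-{3-(methoxymethoxy)-2-(3-methylbut-2-en-1-yl)-4-[2-(trimethylsilyl)ethoxy]phenyl}prop-2-enoic acid | COCOc1cc(OCOC)cc(O/C=C(\C(=O)O)c2ccc(OCC[Si](C)(C)C)c(OCOC)c2CC=C(C)C)c1
F3 | step 9 | (2Z)-3-[3,5-bis(methoxymethoxy)phenoxy]-2-{3-(methoxymethoxy)-2-(3-methylbut-2-en-1-yl)-4-[2-(trimethylsilyl)ethoxy]phenyl}prop-2-enoic trifluoroacetic anhydride | COCOc1cc(OCOC)cc(O/C=C(\C(=O)OC(=O)C(F)(F)F)c2ccc(OCC[Si](C)(C)C)c(OCOC)c2CC=C(C)C)c1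
F4 | step 6 | 1-[3,5-bis(methoxymethoxy)phenoxy]but-3-yn-2-one | COCOc1cc(OCOC)cc(OCC(=O)C#C)c1
F5 | step 6 | 2-[3,5-bis(methoxymethoxy)phenoxy]-1-{5-[2-(trimethylsilyl)ethoxy]-7-oxabicyclo[2.2.1]hepta-2,5-dien-2-yl}ethan-1-one (racemic, one enantiomer drawn) | C[Si](C)(C)CCOC1=C[C@@H]2O[C@H]1C=C2C(=O)COc1cc(OCOC)cc(OCOC)c1
F6 | step 6 | 2-[3,5-bis(methoxymethoxy)phenoxy]-1-{3-hydroxy-4-[2-(trimethylsilyl)ethoxy]phenyl}ethan-1-one | COCOc1cc(OCOC)cc(OCC(=O)c2ccc(OCC[Si](C)(C)C)c(O)c2)c1
F7 | step 6 | 2-[3,5-bis(methoxymethoxy)phenoxy]-1-{3-[(2-methylbut-3-en-2-yl)oxy]-4-[2-(trimethylsilyl)ethoxy]phenyl}ethan-1-one | COCOc1cc(OCOC)cc(OCC(=O)c2ccc(OCC[Si](C)(C)C)c(OC(C)(C)C=C)c2)c1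
F8 | step 5 | 4,4-diethoxybut-2-yn-1-ol | CCOC(OCC)C#CCO
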